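**Retrosynthetic overview**

1. The strategy rests on one feature of the oxolane (O1, C2 aryl, C3 CH2OH, C4 OH and arylmethyl, C5 H2): C5, C4, C3 and the hydroxymethyl carbon on C3 are the four-carbon chain of L-malic acid, whose hydroxyl becomes the C4–OH. C2 is an aroyl carbon that can be attached to C3 as an acyl anion.
2. Last disconnections: the two phenol benzyl ethers and the silyl ether, then O1–C2 (capture of a para-alkoxybenzylic cation by the C5 hydroxyl, aryl trans to the C3 substituent).
3. Key disconnection: C2–C3 and C4–CH2Ar in one operation, by conjugate addition of a lithiated aryl dithiane to an (S,Z)-5-alkylidene-2-tert-butyl-1,3-dioxolan-4-one and benzylation of the resulting enolate, both anti to the tert-butyl group.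
4. The acceptor comes from L-malic acid and pivalaldehyde (cis dioxolanone, borane reduction, silylation, bromination and dehydrobromination). The dithiane and the bromide come from O-benzylvanillin and the corresponding benzyl alcohol.
5. Ring order: dioxolanone as auxiliary ring (step 1, opened in step 9), then the oxolane (step 10). No ring is closed in the key step.

Key step: step 7

Remark: Ar = 4-benzyloxy-3-methoxyphenyl; target ring atoms are numbered O1, C2 (aryl), C3 (CH2OH), C4 (OH, arylmethyl), C5 throughout; the benzylic carbinol made in step 9 is carried as both epimers because step 10 passes through the planar benzylic cation.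

**Route**

Step 1
Reactants: 1 L-malic acid; 2 pivalaldehyde
Product: 3 (2S,4S)-2-tert-butyl-5-oxo-1,3-dioxolane-4-acetic acid (cis acetal)
Conditions: p-TsOH (cat.), H2SO4 (cat.), pentane, reflux, Dean–Stark; recrystallisation
Reagents that add atoms: none
Why: Acid-catalysed acetalisation of the α-hydroxy acid unit with removal of water closes the five-membered dioxolanone in preference to the six-membered dioxanone; the cis acetal is the thermodynamic product and is purified by crystallisation, so the malic acid centre sets the new acetal centre as (S).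

Step 2
Reactants: 3 (2S,4S)-2-tert-butyl-5-oxo-1,3-dioxolane-4-acetic acid
Product: 4 (2S,5S)-2-tert-butyl-5-(2-hydroxyethyl)-1,3-dioxolan-4-one
Conditions: BH3·SMe2, THF, 0 °C to rt; MeOH quench; crude product used at once
Reagents that add atoms: none
Why: Chemoselective borane reduction of the free carboxylic acid, which reacts much faster than the lactone-type carbonyl; the hydroxy lactone is not stored because it can translactonise.

Step 3
Reactants: 4 (2S,5S)-2-tert-butyl-5-(2-hydroxyethyl)-1,3-dioxolan-4-one
Product: 5 (2S,5S)-2-tert-butyl-5-[2-(tert-butyldiphenylsilyloxy)ethyl]-1,3-dioxolan-4-one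
Conditions: t-BuPh2SiCl, imidazole, CH2Cl2, 0 °C to rt
Reagents that add atoms: tert-butyl(chloro)diphenylsilane, CC(C)(C)[Si](Cl)(c1ccccc1)c1ccccc1
Why: Imidazole-promoted silylation of the primary alcohol blocks translactonisation and gives an ether that should survive radical, organolithium, hydride and mild acid conditions up to step 11.

Step 4
Reactants: 5 (2S,5S)-2-tert-butyl-5-[2-(tert-butyldiphenylsilyloxy)ethyl]-1,3-dioxolan-4-one
Product: 7 (S,Z)-2-tert-butyl-5-[2-(tert-butyldiphenylsilyloxy)ethylidene]-1,3-dioxolan-4-one, via bromo lactone 6 (not isolated)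
Conditions: NBS, AIBN (cat.), CCl4 (or PhCF3), reflux; filter; then Et3N, 0 °C to rt
Reagents that add atoms: none
Why: Wohl–Ziegler-type radical bromination at the captodative ring C–H (α to the carbonyl and to the ring oxygen), then dehydrobromination toward the only β-hydrogens gives the exocyclic alkene; the Z isomer (CH2OSi cis to the ring oxygen, away from the carbonyl) should predominate and is freed from any E isomer by chromatography, and the acetal centre is untouched.

Step 5
Reactants: 8 4-benzyloxy-3-methoxybenzaldehyde; 9 propane-1,3-dithiol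
Product: 10 2-(4-benzyloxy-3-methoxyphenyl)-1,3-dithiane
Conditions: BF3·OEt2 (cat.), CH2Cl2, 0 °C to rt
Reagents that add atoms: none
Why: Lewis acid-catalysed dithioacetalisation of the aryl aldehyde.

Step 6
Reactants: 11 (4-benzyloxy-3-methoxyphenyl)methanol
Product: 12 4-benzyloxy-3-methoxybenzyl bromide
Conditions: PBr3, Et2O, 0 °C; used freshly prepared
Reagents that add atoms: phosphorus tribromide, BrP(Br)Br
Why: Conversion of the benzylic alcohol into the bromide through its phosphite ester (SN2 by bromide).

Step 7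
Reactants: 10 2-(4-benzyloxy-3-methoxyphenyl)-1,3-dithiane; 7 (S,Z)-2-tert-butyl-5-[2-(tert-butyldiphenylsilyloxy)ethylidene]-1,3-dioxolan-4-one; 12 4-benzyloxy-3-methoxybenzyl bromide
Product: 15 (2S,5S)-5-(ArCH2)-5-[(1S)-1-(2-Ar-1,3-dithian-2-yl)-2-(tert-butyldiphenylsilyloxy)ethyl]-2-tert-butyl-1,3-dioxolan-4-one, via lithiated dithiane 13 (not isolated), via lithium enolate 14 (not isolated)
Conditions: 10, n-BuLi, THF, −78 to −30 °C; DMPU, then 7, −78 °C; then 12 (excess), −78 to −40 °C
Reagents that add atoms: none
Why: Proposed new method: the lithiated aryl dithiane 13, a soft and charge-delocalised aroyl anion equivalent, should add to the exocyclic β-carbon of the α-alkoxy acrylate unit of 7 (1,4-addition), and the resulting dioxolanone lithium enolate 14 is then C-alkylated at the ring carbon by bromide 12; the closest known reaction types are the tandem conjugate addition of lithiated 2-aryl-1,3-dithianes to butenolides with benzylic halide trapping and the alkylation of tert-butyl dioxolanone enolates, which have not yet been combined on a 5-alkylidene-1,3-dioxolan-4-one. No ring is closed; the two new bonds are C2–C3 and C4–CH2Ar of the later oxolane. The C3 centre is controlled by the tert-butyl group on the acetal carbon, which shields one face of the planar alkylidene lactone so that 13 enters from the other face, and by the Z geometry of the alkene, which turns that face into the configuration that becomes (3R) in the target. The fully substituted C4 centre is controlled by the same tert-butyl group, since 12 also approaches the enolate anti to it and so takes the place of the original hydrogen of malic acid (self-regeneration of the stereocentre). The step needs 1,4- rather than 1,2-addition and addition rather than γ-deprotonation: the DMPU-separated ion pair of an aryl dithiane anion favours conjugate attack, and in the Z alkene the γ-CH2OSi group lies anti to the carbonyl, out of reach of a carbonyl-bound lithium base. The alkylation is kept below −40 °C with the reactive benzylic bromide in excess because the crowded α-oxy enolate is thermally labile.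

Step 8
Reactants: 15 the dithiane dioxolanone from step 7
Product: 16 (2S,5S)-5-(ArCH2)-5-[(2S)-1-Ar-3-(tert-butyldiphenylsilyloxy)-1-oxopropan-2-yl]-2-tert-butyl-1,3-dioxolan-4-one
Conditions: PhI(OCOCF3)2, MeCN–H2O (9:1), 0 °C, short reaction time
Reagents that add atoms: water, O
Why: Oxidative dethioacetalisation by trivalent iodine (sulfur activation, then water adds to the thionium ion); the weakly acidic, non-basic medium should spare the epimerisable centre next to the new ketone, the β-silyloxy group and the acetal.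

Step 9
Reactants: 16 the aryl ketone dioxolanone from step 8
Product: 17 (2S,3R)-2-(ArCH2)-4-Ar-3-[(tert-butyldiphenylsilyloxy)methyl]butane-1,2,4-triol (both C4 epimers)
Conditions: LiAlH4, THF, −20 to 0 °C
Reagents that add atoms: none
Why: Hydride reduction of the aryl ketone and of the dioxolanone: the lactone carbonyl becomes the primary CH2OH (later C5), the acetal collapses to pivalaldehyde (reduced to neopentyl alcohol) and frees the tertiary hydroxyl, and hydride addition to the ketone should be faster than its enolisation.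

Step 10
Reactants: 17 the silyl-protected triol from step 9
Product: 18 (3S,4R,5S)-3-(ArCH2)-5-Ar-4-[(tert-butyldiphenylsilyloxy)methyl]oxolan-3-ol
Conditions: camphorsulfonic acid (cat.), CH2Cl2, 0 °C; quench early with Et3N
Reagents that add atoms: none
Why: Acid ionises the para-benzyloxy-stabilised secondary benzylic alcohol (SN1, quinone methide-like cation) and the primary hydroxyl captures it in a 5-exo-trig closure of the oxolane (O1–C2); the closure is reversible at this benzylic ether, so the aryl group should settle trans to the neighbouring CH2OSi group, giving (S) at C2 from either carbinol epimer.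

Step 11
Reactants: 18 the silyl-protected oxolane from step 10
Product: 19 (3S,4R,5S)-3-(ArCH2)-5-Ar-4-(hydroxymethyl)oxolan-3-ol
Conditions: Bu4NF, THF, rt
Reagents that add atoms: none
Why: Fluoride cleavage of the silyl ether.

Step 12
Reactants: 19 the di-O-benzyl diol from step 11
Product: 20 (3S,4R,5S)-5-(4-hydroxy-3-methoxyphenyl)-3-[(4-hydroxy-3-methoxyphenyl)methyl]-4-(hydroxymethyl)oxolan-3-ol (target)
Conditions: H2 (1 atm), 10 % Pd/C, EtOAc–MeOH, rt; stop after two equivalents of H2
Reagents that add atoms: none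
Why: Hydrogenolysis of the two aryl benzyl ethers, which under neutral conditions at low pressure should cleave faster than the benzylic C2–O1 bond of the oxolane.

**Compound list**

1 | L-malic acid, (S)-2-hydroxybutanedioic acid | OC(=O)C[C@H](O)C(=O)O | starting material
2 | pivalaldehyde (2,2-dimethylpropanal) | CC(C)(C)C=O | starting material
3 | (2S,4S)-2-tert-butyl-5-oxo-1,3-dioxolane-4-acetic acid (cis) | CC(C)(C)[C@H]1O[C@@H](CC(=O)O)C(=O)O1 | intermediate
4 | (2S,5S)-2-tert-butyl-5-(2-hydroxyethyl)-1,3-dioxolan-4-one | CC(C)(C)[C@H]1O[C@@H](CCO)C(=O)O1 | intermediate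
5 | (2S,5S)-2-tert-butyl-5-[2-(tert-butyldiphenylsilyloxy)ethyl]-1,3-dioxolan-4-one | CC(C)(C)[C@H]1O[C@@H](CCO[Si](c2ccccc2)(c2ccccc2)C(C)(C)C)C(=O)O1 | intermediate
6 | 5-bromo-2-tert-butyl-5-[2-(tert-butyldiphenylsilyloxy)ethyl]-1,3-dioxolan-4-one (acetal centre as in 5, C5 epimers) | CC(C)(C)[C@H]1OC(Br)(CCO[Si](c2ccccc2)(c2ccccc2)C(C)(C)C)C(=O)O1 | intermediate
7 | (S,Z)-2-tert-butyl-5-[2-(tert-butyldiphenylsilyloxy)ethylidene]-1,3-dioxolan-4-one | CC(C)(C)[C@@H]1OC(=O)/C(O1)=C/CO[Si](c1ccccc1)(c1ccccc1)C(C)(C)C | intermediate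
8 | 4-benzyloxy-3-methoxybenzaldehyde | COc1cc(C=O)ccc1OCc1ccccc1 | starting material
9 | propane-1,3-dithiol | SCCCS | starting material
10 | 2-(4-benzyloxy-3-methoxyphenyl)-1,3-dithiane | COc1cc(C2SCCCS2)ccc1OCc1ccccc1 | intermediate
11 | (4-benzyloxy-3-methoxyphenyl)methanol | COc1cc(CO)ccc1OCc1ccccc1 | starting material
12 | 4-benzyloxy-3-methoxybenzyl bromide | COc1cc(CBr)ccc1OCc1ccccc1 | intermediate
13 | 2-lithio-2-(4-benzyloxy-3-methoxyphenyl)-1,3-dithiane | [Li]C1(c2ccc(OCc3ccccc3)c(OC)c2)SCCCS1 | intermediate
14 | lithium enolate of the conjugate adduct of 13 and 7 | CC(C)(C)[C@@H]1OC(O[Li])=C(O1)[C@H](CO[Si](c2ccccc2)(c2ccccc2)C(C)(C)C)C2(c3ccc(OCc4ccccc4)c(OC)c3)SCCCS2 | intermediate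
15 | (2S,5S)-5-[(4-benzyloxy-3-methoxyphenyl)methyl]-5-[(1S)-1-[2-(4-benzyloxy-3-methoxyphenyl)-1,3-dithian-2-yl]-2-(tert-butyldiphenylsilyloxy)ethyl]-2-tert-butyl-1,3-dioxolan-4-one | CC(C)(C)[C@@H]1OC(=O)[C@](Cc2ccc(OCc3ccccc3)c(OC)c2)([C@H](CO[Si](c2ccccc2)(c2ccccc2)C(C)(C)C)C2(c3ccc(OCc4ccccc4)c(OC)c3)SCCCS2)O1 | intermediate
16 | (2S,5S)-5-[(4-benzyloxy-3-methoxyphenyl)methyl]-5-[(2S)-1-(4-benzyloxy-3-methoxyphenyl)-3-(tert-butyldiphenylsilyloxy)-1-oxopropan-2-yl]-2-tert-butyl-1,3-dioxolan-4-one | CC(C)(C)[C@@H]1OC(=O)[C@](Cc2ccc(OCc3ccccc3)c(OC)c2)([C@H](CO[Si](c2ccccc2)(c2ccccc2)C(C)(C)C)C(=O)c2ccc(OCc3ccccc3)c(OC)c2)O1 | intermediate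
17 | (2S,3R)-2-[(4-benzyloxy-3-methoxyphenyl)methyl]-4-(4-benzyloxy-3-methoxyphenyl)-3-[(tert-butyldiphenylsilyloxy)methyl]butane-1,2,4-triol (C4 epimers) | OC[C@](O)(Cc1ccc(OCc2ccccc2)c(OC)c1)[C@H](CO[Si](c1ccccc1)(c1ccccc1)C(C)(C)C)C(O)c1ccc(OCc2ccccc2)c(OC)c1 | intermediate
18 | (3S,4R,5S)-3-[(4-benzyloxy-3-methoxyphenyl)methyl]-5-(4-benzyloxy-3-methoxyphenyl)-4-[(tert-butyldiphenylsilyloxy)methyl]oxolan-3-ol | COc1cc(C[C@@]2(O)CO[C@H](c3ccc(OCc4ccccc4)c(OC)c3)[C@H]2CO[Si](c2ccccc2)(c2ccccc2)C(C)(C)C)ccc1OCc1ccccc1 | intermediate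
19 | (3S,4R,5S)-3-[(4-benzyloxy-3-methoxyphenyl)methyl]-5-(4-benzyloxy-3-methoxyphenyl)-4-(hydroxymethyl)oxolan-3-ol | COc1cc(C[C@@]2(O)CO[C@H](c3ccc(OCc4ccccc4)c(OC)c3)[C@H]2CO)ccc1OCc1ccccc1 | intermediate
20 | (3S,4R,5S)-5-(4-hydroxy-3-methoxyphenyl)-3-[(4-hydroxy-3-methoxyphenyl)methyl]-4-(hydroxymethyl)oxolan-3-ol | COc1cc(C[C@@]2(O)CO[C@H](c3ccc(O)c(OC)c3)[C@H]2CO)ccc1O | target

**Step count**

Total: 12 steps. Longest linear sequence: 10 steps (steps 1–4 and 7–12 from L-malic acid); steps 5 and 6 are one-step side branches.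

**Steps most likely to fail**

1. Step 7 (proposed new method). What may go wrong: 1,2-addition to the lactone carbonyl or γ-deprotonation in place of conjugate addition, poor facial selectivity at the exocyclic carbon, or slow C-alkylation of the crowded enolate with protonation or retro-addition on warming. Fallback by known chemistry, setting out from 3 and returning at 19: the dilithio derivative of acid 3 (LiN(SiMe3)2, 2 equiv, THF, −78 °C) is alkylated with 12 anti to the tert-butyl group, a known enolate alkylation with self-regeneration of the stereocentre, to give the benzylated dioxolanone acid F1. Its side-chain acid is converted through the mixed pivalic anhydride (t-BuCOCl, Et3N, then (S)-4-benzyl-1,3-oxazolidin-2-one, LiCl) into the N-acyl oxazolidinone F2. An Evans syn aldol reaction (Bu2BOTf, i-Pr2NEt, CH2Cl2, −78 °C, then aldehyde 8) forms C2–C3 under auxiliary control and should give the aldol adduct F3 with the C3 configuration of the target. LiBH4 (THF–MeOH, 0 °C to rt) removes the auxiliary and opens the dioxolanone to the tetraol F4. The acid closure of step 10 applied to F4 gives 19 directly.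

2. Step 10. What may go wrong: capture of the benzylic cation by the electron-rich arylmethyl ring (Friedel–Crafts closure to a tetralin) instead of by the hydroxyl, or incomplete equilibration to the 2,3-trans ether. Fallback without a benzylic cation, setting out from 16 and returning at 18: ketone 16 is reduced alone with LiBH(s-Bu)3 (THF, −78 °C), where Felkin–Anh addition anti to the fully substituted carbon should give the (S) carbinol at C2. On warming the alkoxide acylates itself on the dioxolanone carbonyl and releases pivalaldehyde, giving the α-hydroxy γ-lactone F5, in which O1–C5 exists as an ester bond and the aryl group is already trans to the C3 substituent. i-Bu2AlH (CH2Cl2, −78 °C) gives the lactol F6, and Et3SiH with BF3·OEt2 at −78 °C removes the anomeric hydroxyl through the C5 oxocarbenium ion to give 18.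

3. Step 4. What may go wrong: hydrogen abstraction at the acetal C–H or at the CH2OSi position instead of the ring C–H, hydrolysis of the bromo lactone, or an E/Z mixture in the elimination. Fallback by enolate chemistry, setting out from 5 and returning at 7: deprotonation of 5 with LiN(i-Pr)2 (THF, −78 °C) and trapping of the enolate with PhSeBr anti to the tert-butyl group gives the selenide F7. Oxidation with H2O2 (CH2Cl2, pyridine, 0 °C) and syn-elimination of the selenoxide, whose only β-hydrogens are on the side chain, gives 7.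

**Further compounds**

F1 | step 7 | (2S,4S)-4-[(4-benzyloxy-3-methoxyphenyl)methyl]-2-tert-butyl-5-oxo-1,3-dioxolane-4-acetic acid | CC(C)(C)[C@@H]1OC(=O)[C@](Cc2ccc(OCc3ccccc3)c(OC)c2)(CC(=O)O)O1
F2 | step 7 | (S)-4-benzyl-3-{[(2S,4S)-4-[(4-benzyloxy-3-methoxyphenyl)methyl]-2-tert-butyl-5-oxo-1,3-dioxolan-4-yl]acetyl}-1,3-oxazolidin-2-one | CC(C)(C)[C@@H]1OC(=O)[C@](Cc2ccc(OCc3ccccc3)c(OC)c2)(CC(=O)N2[C@@H](Cc3ccccc3)COC2=O)O1
F3 | step 7 | syn aldol adduct of F2 with aldehyde 8 (aryl carbinol on the side-chain α-carbon) | CC(C)(C)[C@@H]1OC(=O)[C@](Cc2ccc(OCc3ccccc3)c(OC)c2)([C@@H]([C@H](O)c2ccc(OCc3ccccc3)c(OC)c2)C(=O)N2[C@@H](Cc3ccccc3)COC2=O)O1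
F4 | step 7 | (2S,3R,4S)-2-[(4-benzyloxy-3-methoxyphenyl)methyl]-4-(4-benzyloxy-3-methoxyphenyl)-3-(hydroxymethyl)butane-1,2,4-triol | OC[C@](O)(Cc1ccc(OCc2ccccc2)c(OC)c1)[C@H](CO)[C@H](O)c1ccc(OCc2ccccc2)c(OC)c1
F5 | step 10 | (3S,4R,5S)-3-[(4-benzyloxy-3-methoxyphenyl)methyl]-5-(4-benzyloxy-3-methoxyphenyl)-4-[(tert-butyldiphenylsilyloxy)methyl]-3-hydroxyoxolan-2-one | COc1cc(C[C@@]2(O)C(=O)O[C@H](c3ccc(OCc4ccccc4)c(OC)c3)[C@H]2CO[Si](c2ccccc2)(c2ccccc2)C(C)(C)C)ccc1OCc1ccccc1
F6 | step 10 | (3S,4R,5S)-3-[(4-benzyloxy-3-methoxyphenyl)methyl]-5-(4-benzyloxy-3-methoxyphenyl)-4-[(tert-butyldiphenylsilyloxy)methyl]oxolane-2,3-diol (anomers) | COc1cc(C[C@@]2(O)C(O)O[C@H](c3ccc(OCc4ccccc4)c(OC)c3)[C@H]2CO[Si](c2ccccc2)(c2ccccc2)C(C)(C)C)ccc1OCc1ccccc1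
F7 | step 4 | 2-tert-butyl-5-(phenylselanyl)-5-[2-(tert-butyldiphenylsilyloxy)ethyl]-1,3-dioxolan-4-one (PhSe trans to tert-butyl) | CC(C)(C)[C@H]1O[C@@]([Se]c2ccccc2)(CCO[Si](c2ccccc2)(c2ccccc2)C(C)(C)C)C(=O)O1
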